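**Plan**

Ring numbering used below: C1 (ring C=O next to the quaternary carbon), C2 (bears the 3-phenylpropanoyl group, whose carbonyl carbon is C7), C3 (enol), C4 (prenyl), C5 (enol), C6 (quaternary, OMe and prenyl).
Retrosynthesis: the ring bonds C2–C3 and C4–C5 are cut together, which leaves a two-carbon ynolate (C3–C4 with its prenyl group) and the chain C5–C6–C1–C2–C7; then the C1–C2 bond of the β-diketone and the C6–prenyl bond of a methoxymalonate are cut.
Enabling feature: the core is a cyclohexane-1,3,5-trione, so C1, C3 and C5 are acyl carbons and C2 and C4 enolate carbons; C3–C4 is therefore a ketene anion, and the enol oxygen on C7 can hold C5 as a six-membered enol lactone (a 2H-pyran-2,4(3H)-dione, ring O–C5–C6–C1–C2–C7) that is not in the target.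
Forward: malonate, prenylation, desymmetrisation, β-diketo ester, enol lactone; the ynolate, made in the same flask from an α,α-dibromo ester, then opens the lactone at C5 and the freed diketonate closes the carbocycle at C3, so the temporary ring is spent in the step that builds the final one and its oxygen ends as the C7 carbonyl oxygen.
Stereochemistry: the only stereocentre, C6, is set by enzymatic desymmetrisation of the prochiral malonate and is quaternary; no later step makes or breaks a bond at C6, so it cannot be scrambled.

Key step: step 7

Assumption: pig liver esterase is taken to hydrolyse the pro-R ester group of 3, which gives the (S)-acid 4; if it prefers the other group, the resolution given as fallback for step 2 supplies the same acid.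

**Route**

Step 1
Reactants: 1 dimethyl 2-methoxypropanedioate; 2 1-bromo-3-methylbut-2-ene (prenyl bromide)
Product: 3 dimethyl 2-methoxy-2-(3-methylbut-2-en-1-yl)propanedioate
Conditions: NaH, THF, 0 °C to rt
Reagents that add atoms: none
Why: Malonic ester alkylation, in which the sodium enolate of the α-methoxy malonate attacks the primary allylic bromide by SN2 at carbon; the product has two identical ester groups and is still achiral.

Step 2
Reactants: 3 dimethyl 2-methoxy-2-(3-methylbut-2-en-1-yl)propanedioate
Product: 4 (2S)-2-methoxy-2-(methoxycarbonyl)-5-methylhex-4-enoic acid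
Conditions: pig liver esterase, phosphate buffer (pH 7.5)/DMSO 9:1, 25 °C, 1 M NaOH by pH-stat; then 1 M HCl to pH 2
Reagents that add atoms: water, O
Why: Enzymatic desymmetrisation of a prochiral α,α-disubstituted malonate, in which the esterase hydrolyses only one of the two enantiotopic ester groups (small methoxy group against large prenyl group in the active site) and thereby creates the C6 stereocentre, while the anionic half-ester is no longer a substrate.

Step 3
Reactants: 4 (2S)-2-methoxy-2-(methoxycarbonyl)-5-methylhex-4-enoic acid; 5 4-phenylbutan-2-one
Product: 7 methyl (2S)-2-methoxy-2-(3-methylbut-2-en-1-yl)-3,5-dioxo-7-phenylheptanoate, via acid chloride 6 (not isolated)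
Conditions: (COCl)2, DMF (cat.), CH2Cl2, 0 °C to rt, then evaporation; 5 (2.2 equiv), LiN(i-Pr)2 (2.2 equiv), THF, −78 °C, then 6 in THF, −78 °C; aq. NH4Cl
Reagents that add atoms: none
Why: Acid chloride formation through the chloroiminium (Vilsmeier-type) intermediate, safe for C6 because it bears no hydrogen, followed by crossed Claisen C-acylation of the kinetic methyl-side lithium enolate of 5; the second equivalent of enolate deprotonates the β-diketone as it forms and turns any O-acylated enol ester into the same diketonate, and at −78 °C the acid chloride reacts far faster than the methyl ester.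

Step 4
Reactants: 7 methyl (2S)-2-methoxy-2-(3-methylbut-2-en-1-yl)-3,5-dioxo-7-phenylheptanoate
Product: 9 (3S)-3-methoxy-3-(3-methylbut-2-en-1-yl)-6-(2-phenylethyl)-2H-pyran-2,4(3H)-dione, via keto acid 8 (not isolated)
Conditions: LiOH, THF/H2O, 0 °C to rt; 1 M HCl to pH 2 at 0 °C, extraction (CH2Cl2); then EDC·HCl, DMAP (cat.), CH2Cl2, 0 °C
Reagents that add atoms: none
Why: Saponification of the α-alkoxy ester while the β-diketone is protected as its enolate, followed by carbodiimide (Steglich-type) lactonisation in which the enol oxygen on C7 attacks the activated carboxyl group in a 6-exo-trig closure, the only ring size open to the diketone oxygens; the β-keto acid 8 is kept at 0 °C and used at once so that it does not lose CO2, and C6 is not touched.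

Step 5
Reactants: 10 2-methylbut-3-en-2-ol; 11 1,1,1-triethoxyethane (triethyl orthoacetate)
Product: 13 ethyl 5-methylhex-4-enoate, via ketene acetal 12 (not isolated)
Conditions: EtCO2H (cat.), 140 °C, EtOH distilled off
Reagents that add atoms: none
Why: Johnson orthoester Claisen rearrangement, in which acid-catalysed exchange and loss of ethanol give ketene acetal 12 and its [3,3]-sigmatropic shift through a chair transition state turns the tertiary allylic alcohol into the 3-methylbut-2-enyl end of the new ester.

Step 6
Reactants: 13 ethyl 5-methylhex-4-enoate
Product: 15 ethyl 2,2-dibromo-5-methylhex-4-enoate, via bromo ester 14 (not isolated)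
Conditions: LiN(i-Pr)2, THF, −78 °C, then BrCCl2CCl2Br; second cycle in the same flask (LiN(i-Pr)2, then BrCCl2CCl2Br), −78 to 0 °C
Reagents that add atoms: 1,2-dibromo-1,1,2,2-tetrachloroethane, BrC(Cl)(Cl)C(Cl)(Cl)Br
Why: Twofold α-bromination of an ester lithium enolate by a positive-bromine donor that does not add to the trisubstituted alkene, the second deprotonation being easier than the first because bromo ester 14 is the stronger acid.

Step 7
Reactants: 15 ethyl 2,2-dibromo-5-methylhex-4-enoate; 9 (3S)-3-methoxy-3-(3-methylbut-2-en-1-yl)-6-(2-phenylethyl)-2H-pyran-2,4(3H)-dione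
Product: 18 helihumulone [(6R)-3,5-dihydroxy-6-methoxy-4,6-bis(3-methylbut-2-en-1-yl)-2-(3-phenylpropanoyl)cyclohexa-2,4-dien-1-one], via lithium ynolate 16 (not isolated), via acylketene enolate 17 (not isolated)
Conditions: 15 (2.0 equiv), t-BuLi (8.0 equiv), THF, −78 to 0 °C; then 9 added at −78 °C, to 0 °C; 1 M HCl
Reagents that add atoms: none
Why: Proposed new method: double lithium–bromine exchange on 15 and loss of lithium ethoxide from the ester dianion give ynolate 16 (the known route from α,α-dibromo esters), whose carbon terminus C4 adds to the lactone carbonyl C5 of 9; the tetrahedral adduct expels the enolate oxygen on C7 (a β-diketonate, a far better leaving group than the alkoxide of a simple ester, so that collapse to acylketene 17 should outrun closure to a β-lactone enolate), and the freed diketonate carbon C2 then adds to the ketene carbon C3 to give the lithium salt of 18 with no atom of 9 or 16 lost. The closest known reaction types are the tandem addition–Dieckmann reactions of ynolates with keto esters, the ring-opening Claisen acylation of enolates by enol lactones and the C-acylation of 1,3-dicarbonyl compounds by acylketenes. The carbocycle closes by a 6-(enolexo)-exo-dig attack (exo with respect to the ketene C=O bond) in the plane of the ketene, the geometry of the known six-ring lactonisations of acylketenes, and the pyrandione ring is opened in the same operation, so that its oxygen ends as the C7 carbonyl oxygen. No stereocentre is formed: C6 is quaternary and no bond to it is made or broken, so the configuration of 9 is carried into 18 (the descriptor changes from S to R only because the CIP ranks of C1 and C5 are exchanged). The step needs site selectivity for C5 over the C1 ketone and the conjugate position C7, which is secured because C5 is the only carbonyl carbon with a leaving group, C1 is a deactivated vinylogous ester carbonyl and the slim, hard, weakly basic ynolate prefers 1,2-addition, and it needs the ynolate carbon to outrun the aggregated lithium ethoxide formed beside it, which should hold at −78 °C; regioselectivity in the ring closure is fixed because C4 is the only carbanion and C3 the only ketene carbon, so the CH2 group next to C7 cannot compete as it would in a Dieckmann closure of a triacylmethane. O-acylation of the diketonate by the ketene can revert by E1cB of the enol lactone enolate, whereas C-acylation ends in the stabilised vinylogous carboxylate of the trione, whose remaining acidic proton on C2 is taken by lithium ethoxide or by the excess ynolate.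

**Compound list**

1 | dimethyl 2-methoxypropanedioate | COC(=O)C(OC)C(=O)OC | starting material
2 | 1-bromo-3-methylbut-2-ene | CC(C)=CCBr | starting material
3 | dimethyl 2-methoxy-2-(3-methylbut-2-en-1-yl)propanedioate | COC(=O)C(OC)(CC=C(C)C)C(=O)OC | intermediate
4 | (2S)-2-methoxy-2-(methoxycarbonyl)-5-methylhex-4-enoic acid | CO[C@@](C(=O)OC)(CC=C(C)C)C(=O)O | intermediate
5 | 4-phenylbutan-2-one | CC(=O)CCc1ccccc1 | starting material
6 | methyl (2R)-2-(chlorocarbonyl)-2-methoxy-5-methylhex-4-enoate (same spatial arrangement as 4) | CO[C@@](C(=O)OC)(CC=C(C)C)C(=O)Cl | intermediate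
7 | methyl (2S)-2-methoxy-2-(3-methylbut-2-en-1-yl)-3,5-dioxo-7-phenylheptanoate | CO[C@@](C(=O)OC)(CC=C(C)C)C(=O)CC(=O)CCc1ccccc1 | intermediate
8 | (2S)-2-methoxy-2-(3-methylbut-2-en-1-yl)-3,5-dioxo-7-phenylheptanoic acid | CO[C@@](C(=O)O)(CC=C(C)C)C(=O)CC(=O)CCc1ccccc1 | intermediate
9 | (3S)-3-methoxy-3-(3-methylbut-2-en-1-yl)-6-(2-phenylethyl)-2H-pyran-2,4(3H)-dione | CO[C@@]1(CC=C(C)C)C(=O)C=C(CCc2ccccc2)OC1=O | intermediate
10 | 2-methylbut-3-en-2-ol | CC(C)(O)C=C | starting material
11 | 1,1,1-triethoxyethane | CCOC(C)(OCC)OCC | starting material
12 | 1-ethoxy-1-[(2-methylbut-3-en-2-yl)oxy]ethene | C=C(OCC)OC(C)(C)C=C | intermediate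
13 | ethyl 5-methylhex-4-enoate | CCOC(=O)CCC=C(C)C | intermediate
14 | ethyl 2-bromo-5-methylhex-4-enoate (racemic) | CCOC(=O)C(Br)CC=C(C)C | intermediate
15 | ethyl 2,2-dibromo-5-methylhex-4-enoate | CCOC(=O)C(Br)(Br)CC=C(C)C | intermediate
16 | lithium 5-methylhex-4-en-1-yn-1-olate | [Li+].[O-]C#CCC=C(C)C | intermediate
17 | lithium enolate (over the 5,7-diketone) of (4S)-4-methoxy-2,4-bis(3-methylbut-2-en-1-yl)-3,5,7-trioxo-9-phenylnon-1-en-1-one, an acylketene | CO[C@@](C(=O)C(CC=C(C)C)=C=O)(CC=C(C)C)C(=O)C=C([O-])CCc1ccccc1.[Li+] | intermediate
18 | helihumulone, (6R)-3,5-dihydroxy-6-methoxy-4,6-bis(3-methylbut-2-en-1-yl)-2-(3-phenylpropanoyl)cyclohexa-2,4-dien-1-one (drawn as the dienol tautomer) | CO[C@@]1(CC=C(C)C)C(=O)C(C(=O)CCc2ccccc2)=C(O)C(CC=C(C)C)=C1O | target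

**Step count**

Total steps: 7. Longest linear sequence: 5 steps (1, 2, 3, 4, 7); the ynolate branch (steps 5, 6) joins in step 7.

**Steps most likely to fail**

Step 7 (bears the label "Proposed new method:"). What may go wrong: the tetrahedral adduct closes to a β-lactone enolate and follows the olefination path, the ynolate adds to the C1 ketone, the diketonate is acylated on oxygen without return, or lithium ethoxide opens the enol lactone before the ynolate does. The fallback uses known chemistry and no alkoxide in its first operation, sets out from 9 (with ester 13 from the route) and comes back at 18. The lithium enolate of 13 (LiN(i-Pr)2, THF, −78 °C, 2.2 equiv) should open the enol lactone by Claisen acylation at C5 and give, after aqueous acid, the open-chain ester ethyl (4S)-4-methoxy-2,4-bis(3-methylbut-2-en-1-yl)-3,5,7-trioxo-9-phenylnonanoate F1 (both epimers at the new β-keto ester carbon, which becomes trigonal again). This is then closed in a separate operation by base-mediated Claisen (Dieckmann-type) C-acylation of the diketone carbon C2 by the β-keto ester (DBU, toluene, 80 °C), the closure known from triketo esters to acylphloroglucinols. The six-membered Claisen closure is the one driven forward by the stabilised trione anion, and loss of ethanol gives 18.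

Step 2. What may go wrong: poor discrimination between the enantiotopic ester groups, or the opposite sense of hydrolysis. The fallback sets out from 3 and comes back at 4. Monosaponification (KOH, 1 equiv, MeOH, 0 °C) should give racemic 2-methoxy-2-(methoxycarbonyl)-5-methylhex-4-enoic acid F2. This is resolved by fractional crystallisation of its salt with enantiopure 1-phenylethanamine, 1-phenylethanaminium (2S)-2-methoxy-2-(methoxycarbonyl)-5-methylhex-4-enoate F3; the amine is used as whichever enantiomer gives the less soluble salt of the (S)-acid. Acidification of the salt releases 4.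

Step 4. What may go wrong: loss of CO2 from the β-keto acid before the lactone closes, or hydrolytic reopening of the enol lactone. The fallback avoids any β-keto acid, sets out from 3 and comes back at 9. Full saponification (LiOH, THF/H2O) should give 2-methoxy-2-(3-methylbut-2-en-1-yl)propanedioic acid F4, and (COCl)2 with DMF (cat.) its dichloride 2-methoxy-2-(3-methylbut-2-en-1-yl)propanedioyl dichloride F5. The silyl enol ether trimethyl[(4-phenylbut-1-en-2-yl)oxy]silane F6 is made from 5 (LiN(i-Pr)2, Me3SiCl, THF, −78 °C). Double acylation of F6 by F5 (Et2O, −20 °C; C-acylation, then closure through the enol oxygen) should give racemic 3-methoxy-3-(3-methylbut-2-en-1-yl)-6-(2-phenylethyl)-2H-pyran-2,4(3H)-dione F7. The (S)-enantiomer 9 is then separated by preparative chromatography on a chiral stationary phase.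

Further compounds
F1 | step 7 | ethyl (4S)-4-methoxy-2,4-bis(3-methylbut-2-en-1-yl)-3,5,7-trioxo-9-phenylnonanoate | CO[C@@](C(=O)C(CC=C(C)C)C(=O)OCC)(CC=C(C)C)C(=O)CC(=O)CCc1ccccc1
F2 | step 2 | racemic 2-methoxy-2-(methoxycarbonyl)-5-methylhex-4-enoic acid | COC(=O)C(OC)(CC=C(C)C)C(=O)O
F3 | step 2 | 1-phenylethanaminium (2S)-2-methoxy-2-(methoxycarbonyl)-5-methylhex-4-enoate (amine stereocentre left unspecified in the SMILES) | CO[C@@](C(=O)OC)(CC=C(C)C)C(=O)[O-].CC([NH3+])c1ccccc1
F4 | step 4 | 2-methoxy-2-(3-methylbut-2-en-1-yl)propanedioic acid | OC(=O)C(OC)(CC=C(C)C)C(=O)O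
F5 | step 4 | 2-methoxy-2-(3-methylbut-2-en-1-yl)propanedioyl dichloride | ClC(=O)C(OC)(CC=C(C)C)C(=O)Cl
F6 | step 4 | trimethyl[(4-phenylbut-1-en-2-yl)oxy]silane | C=C(CCc1ccccc1)O[Si](C)(C)C
F7 | step 4 | racemic 3-methoxy-3-(3-methylbut-2-en-1-yl)-6-(2-phenylethyl)-2H-pyran-2,4(3H)-dione | COC1(CC=C(C)C)C(=O)C=C(CCc2ccccc2)OC1=O
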